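**Retrosynthetic overview**
1. Key disconnection, ring B aryl–CH2 bond: 3-bromo-5-methoxyphenol 1 + propanal 2. Hydrazine 3 turns the aldehyde carbon into a propyl carbanion equivalent (N–H hydrazone 4, then diazene 5, loss of N2) ⇒ 3-methoxy-5-propylphenol 6.
2. Ring B C1 carbon: formylation para to the free OH (iminium salt 7) ⇒ hydroxy aldehyde 8. The CHO serves as a masked CO2H, so no protecting group is needed.
3. Ring A is bought with its pentyl chain as olivetol dimethyl ether 9; iodination next to the chain ⇒ iodide 10.
4. Depside link: the aryl–C(=O) and C(=O)–O bonds are made together by carbonylative coupling of 10, CO and 8 ⇒ depside aldehyde 11. The last step, CHO → CO2H, gives target 12.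
5. Ring formation: none. Both benzene rings are bought intact; ring B is elaborated first and ring A is joined to it in step 4.

Assumption: the SMILES holds no stereocentre and no stereogenic double bond, so the target (2,2'-di-O-methylstenosporic acid) is achiral and needs no stereocontrol.

**Route**

Step 1
Reactants: 1 3-bromo-5-methoxyphenol; 2 propanal; 3 hydrazine monohydrate
Product: 6 3-methoxy-5-propylphenol, via propanal hydrazone 4 (not isolated), via benzylic diazene 5 (not isolated)
Conditions: 2 (2.0 equiv), 3 (2.2 equiv), THF, rt, 30 min, Na2SO4; then 1, Ni(cod)2 (10 mol %), PMe3 (40 mol %), LiOt-Bu (3.5 equiv), 1,4-dioxane, 80 °C, 24 h; aq NH4Cl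
Reagents that add atoms: none
Why: Proposed new method: the N–H hydrazone 4 reverses the polarity of the electrophilic aldehyde carbon of 2, so that after oxidative addition of the C–Br bond of 1 to zerovalent nickel the deprotonated hydrazone binds as an aza-allyl ligand (leaving little room for beta-hydride elimination), C–C reductive elimination gives diazene 5, and 5 loses N2 in Wolff–Kishner fashion through a benzylic anion to give 6, the phenoxide being meta to bromine and so not feeding electron density into the reacting carbon; the closest known reaction type is the nickel-catalysed denitrogenative cross-coupling of aryl aldehyde N–H hydrazones with aryl halides and phenol derivatives, stretched here to an unbranched aliphatic hydrazone and a free bromophenol, and the transient stereocentre of 5 disappears with N2.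

Step 2
Reactants: 6 3-methoxy-5-propylphenol
Product: 8 4-hydroxy-2-methoxy-6-propylbenzaldehyde, via aryl iminium salt 7 (not isolated)
Conditions: POCl3 (2.0 equiv), DMF, 0 °C to rt, 16 h; then ice/H2O, 1 h; chromatography
Reagents that add atoms: N,N-dimethylformamide CN(C)C=O; water O
Why: Vilsmeier–Haack formylation, in which the free OH is the strongest para director so that, as with 3,5-dimethoxyphenol, the chloroiminium ion attacks mainly para to OH (between OMe and propyl), hydrolysis of 7 gives 8, and the minor chelated ortho-hydroxy aldehydes are much less polar and are removed on silica; no stereocentre is formed.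

Step 3
Reactants: 9 1,3-dimethoxy-5-pentylbenzene (olivetol dimethyl ether)
Product: 10 2-iodo-1,5-dimethoxy-3-pentylbenzene
Conditions: NIS (1.05 equiv), TFA (10 mol %), MeCN, 0 °C to rt, dark, 2 h
Reagents that add atoms: N-iodosuccinimide O=C1CCC(=O)N1I
Why: Electrophilic aromatic iodination, which in 3,5-dimethoxyalkylbenzenes goes para to one OMe and ortho to the other (next to the alkyl chain) and not into the crowded position between the two OMe groups, one equivalent of NIS stopping at the monoiodide.

Step 4
Reactants: 10 2-iodo-1,5-dimethoxy-3-pentylbenzene; 8 4-hydroxy-2-methoxy-6-propylbenzaldehyde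
Product: 11 4-formyl-3-methoxy-5-propylphenyl 2,4-dimethoxy-6-pentylbenzoate
Conditions: Pd(OAc)2 (5 mol %), Xantphos (7.5 mol %), K2CO3 (2.0 equiv), CO (10 bar), toluene, 110 °C, 16 h
Reagents that add atoms: carbon monoxide [C-]#[O+]
Why: Heck-type carbonylative esterification (aryloxycarbonylation), that is oxidative addition of the C–I bond to zerovalent palladium, CO insertion and acyl transfer to the readily formed phenoxide of the acidic para-formylphenol 8, supported by the known alkoxycarbonylation under CO pressure of 3,5-dimethoxyaryl iodides flanked by OMe and CH2R, with the non-enolisable aldehyde inert under these conditions.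

Step 5
Reactants: 11 4-formyl-3-methoxy-5-propylphenyl 2,4-dimethoxy-6-pentylbenzoate
Product: 12 4-[(2,4-dimethoxy-6-pentylbenzoyl)oxy]-2-methoxy-6-propylbenzoic acid (target)
Conditions: NaClO2 (3 equiv), NaH2PO4 (3 equiv), 2-methyl-2-butene (20 equiv), t-BuOH/THF/H2O, 0 °C to rt, 6 h
Reagents that add atoms: sodium chlorite [Na+].[O-]Cl=O
Why: Pinnick (Lindgren–Kraus) oxidation, which converts the hindered aryl aldehyde to the acid at about pH 4, where the hindered aryl ester is not hydrolysed, while the large excess of 2-methyl-2-butene keeps the electron-rich ring A from being chlorinated; this oxidation is established for depside aldehydes.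

**Compound list**
1 | 3-bromo-5-methoxyphenol | COc1cc(O)cc(Br)c1 | starting material
2 | propanal | CCC=O | starting material
3 | hydrazine monohydrate | NN.O | starting material
4 | (E)-propanal hydrazone (propylidenehydrazine) | CC/C=N/N | intermediate
5 | 3-(1-diazenylpropyl)-5-methoxyphenol (racemic, transient) | CCC(N=N)c1cc(O)cc(OC)c1 | intermediate
6 | 3-methoxy-5-propylphenol | CCCc1cc(O)cc(OC)c1 | intermediate
7 | [(4-hydroxy-2-methoxy-6-propylphenyl)methylidene]dimethylammonium dichlorophosphate | CCCc1cc(O)cc(OC)c1C=[N+](C)C.[O-]P(=O)(Cl)Cl | intermediate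
8 | 4-hydroxy-2-methoxy-6-propylbenzaldehyde | CCCc1cc(O)cc(OC)c1C=O | intermediate
9 | 1,3-dimethoxy-5-pentylbenzene (olivetol dimethyl ether) | CCCCCc1cc(OC)cc(OC)c1 | starting material
10 | 2-iodo-1,5-dimethoxy-3-pentylbenzene | CCCCCc1cc(OC)cc(OC)c1I | intermediate
11 | 4-formyl-3-methoxy-5-propylphenyl 2,4-dimethoxy-6-pentylbenzoate | CCCCCc1cc(OC)cc(OC)c1C(=O)Oc1cc(CCC)c(C=O)c(OC)c1 | intermediate
12 | 4-[(2,4-dimethoxy-6-pentylbenzoyl)oxy]-2-methoxy-6-propylbenzoic acid (achiral) | CCCCCc1cc(OC)cc(OC)c1C(=O)Oc1cc(CCC)c(C(=O)O)c(OC)c1 | target

**Step count**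
- Total step count: 5.
- Longest linear sequence: 4 steps (1 → 6 → 8 → 11 → 12, that is steps 1, 2, 4 and 5). Step 3 is the one-step side branch.

**Steps most likely to fail**

Risk 1 (step 1).
- Failure modes: an unbranched aliphatic N–H hydrazone is less acidic than the aryl aldehyde hydrazones for which this nickel coupling works best. It can collapse to the azine or be reduced to propane. The alkylnickel stage can undergo beta-hydride elimination. The lithium phenoxide of 1 may add slowly to the metal.
- Fallback: it sets out from 1 and 2 and comes back at 6. It keeps the aldehyde carbon as the nucleophilic partner but changes both the metal and the mechanism.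
- Aldehyde 2 is condensed with TsNHNH2 (MeOH, rt) to propanal N-tosylhydrazone F1. F1 is coupled with 1 (Pd2(dba)3, XPhos, LiOt-Bu, dioxane, 100 °C) by diazo formation, palladium carbene formation, aryl migration and beta-hydride elimination. This gives 3-methoxy-5-[(E)-prop-1-en-1-yl]phenol F2. Hydrogenation (H2, Pd/C, EtOAc, rt) then gives 6.

Risk 2 (step 4).
- Failure modes: the iodide carries two ortho substituents and is electron-rich, and the phenoxide of 8 is a weak nucleophile. Hydrodeiodination, or hydrolysis to the acid, may win over ester formation.
- Fallback: it sets out from 10 and comes back at 11. It separates C–C from C–O bond formation.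
- Iodine–lithium exchange (n-BuLi, THF, −78 °C) gives (2,4-dimethoxy-6-pentylphenyl)lithium F3. A CO2 quench and acid work-up give 2,4-dimethoxy-6-pentylbenzoic acid F4.
- F4 is activated with trifluoroacetic anhydride (toluene, rt) as 2,4-dimethoxy-6-pentylbenzoic trifluoroacetic anhydride F5. F5 acylates 8 in the same flask to give 11. This is the classical way to esterify hindered depside acids.

Risk 3 (step 2).
- Failure mode: formylation para to OMe, or between OH and OMe, may compete more than expected and lower the yield of 8.
- Fallback: it sets out from 6 and comes back at 11. It removes the regiochemical question by symmetry.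
- BBr3 (CH2Cl2, −78 °C to rt) gives 5-propylresorcinol F6. Vilsmeier formylation of F6 gives 2,4-dihydroxy-6-propylbenzaldehyde F7.
- F7 is coupled with 10 and CO under the conditions of step 4. Reaction occurs at the free, more acidic 4-OH, because the 2-OH is chelated to the aldehyde. The product is 4-formyl-3-hydroxy-5-propylphenyl 2,4-dimethoxy-6-pentylbenzoate F8. Methylation of the remaining OH (MeI, K2CO3, acetone, reflux) gives 11.

Further compounds
F1 | step 1 | propanal N-tosylhydrazone | CC/C=N/NS(=O)(=O)c1ccc(C)cc1
F2 | step 1 | 3-methoxy-5-[(E)-prop-1-en-1-yl]phenol | C/C=C/c1cc(O)cc(OC)c1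
F3 | step 4 | (2,4-dimethoxy-6-pentylphenyl)lithium | [Li]c1c(CCCCC)cc(OC)cc1OC
F4 | step 4 | 2,4-dimethoxy-6-pentylbenzoic acid | CCCCCc1cc(OC)cc(OC)c1C(=O)O
F5 | step 4 | 2,4-dimethoxy-6-pentylbenzoic trifluoroacetic anhydride | CCCCCc1cc(OC)cc(OC)c1C(=O)OC(=O)C(F)(F)F
F6 | step 2 | 5-propylresorcinol (divarinol) | CCCc1cc(O)cc(O)c1
F7 | step 2 | 2,4-dihydroxy-6-propylbenzaldehyde | CCCc1cc(O)cc(O)c1C=O
F8 | step 2 | 4-formyl-3-hydroxy-5-propylphenyl 2,4-dimethoxy-6-pentylbenzoate | CCCCCc1cc(OC)cc(OC)c1C(=O)Oc1cc(CCC)c(C=O)c(O)c1
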